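**Retrosynthetic overview** (drimane numbering C1–C12, C11 = benzylic CH2, C12 = exocyclic CH2; quinol ring C1'–C6', C1' bears C11, C2' = ketone, C5' = carbinol)
1. Epoxyquinol last, from para-methoxyphenol 23: oxidation to the quinone monoketal, tartrate-controlled nucleophilic epoxidation of C1'=C6', ketal hydrolysis, hydroxyl-directed reduction at C5'.
2. C9–C11 bond: benzylation of bicyclic beta-keto ester 12 with bromide 18; the ester (activating group) is then removed and C8=O becomes the exocyclic methylene by Wittig reaction.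
3. Ring B (C9–C10 bond): SnCl4 cation–olefin cyclization of monocyclic beta-keto ester 11, which relays the single stereocentre C5 to C10 and C9 in one event.
4. Ring A (C2–C3 and C4–C5 bonds together): catalytic enantioselective Diels–Alder reaction of diene ester 5 (C2=C1–C10=C5) with methacrolein (C3=C4). Enabling feature: ring A (C1, C2, C3, C4, C5, C10) has the gem-dimethyl carbon C4 next to the ring-fusion methine C5, so at the cyclohex-1(10)-ene level it is the "ortho" adduct of a 1,2-dialkyl diene and an alpha-methyl enal, whose formyl carbon is the second C4 methyl at a higher oxidation level.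
5. Ring order: A (step 3), B (step 6), then dearomatization and oxidation of the six-membered quinol ring (steps 16–19).

Key step: step 3

Assumption: the (S)-oxazaborolidinium salt in step 3 and D-(−)-diisopropyl tartrate in step 17 are taken as the enantiomers that give the configurations drawn; the mirror-image catalyst or tartrate is used if the facial sense proves opposite.

**Route**

Step 1
Reactants: 1 methyl 4-oxobutanoate; 2 2-(triphenylphosphoranylidene)propanal
Product: 3 methyl (4E)-5-methyl-6-oxohex-4-enoate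
Conditions: PhMe, 90 °C
Reagents that add atoms: none
Why: Wittig olefination with a formyl-stabilized ylide should give the (E)-trisubstituted enal, the saturated aldehyde of 1 reacting much faster than the conjugated aldehyde of the product.

Step 2
Reactants: 3 methyl (4E)-5-methyl-6-oxohex-4-enoate; 4 methyltriphenylphosphonium bromide
Product: 5 methyl (4E)-5-methylhepta-4,6-dienoate
Conditions: 4, n-BuLi, THF, 0 °C; then 3, −78 to 0 °C
Reagents that add atoms: none
Why: Wittig methylenation of the enal is faster than attack on the methyl ester and leaves the E double bond untouched, giving the 1,3-diene.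

Step 3
Reactants: 5 methyl (4E)-5-methylhepta-4,6-dienoate; 6 methacrolein
Product: 7 methyl 3-[(1R,6S)-6-formyl-2,6-dimethylcyclohex-2-en-1-yl]propanoate
Conditions: 6 (3 equiv), (S)-1-(2-methylphenyl)-3,3-diphenyltetrahydro-1H,3H-pyrrolo[1,2-c][1,3,2]oxazaborole (20 mol %), HNTf2 (20 mol %), CH2Cl2, −78 to −40 °C
Reagents that add atoms: none
Why: The protonated oxazaborolidine binds methacrolein at boron and through a formyl C–H···O contact, and the s-cis (E)-diene adds in a concerted, asynchronous [4+2] cycloaddition; the closest precedent is the oxazaborolidinium-catalysed Diels–Alder reaction of 2-substituted acroleins with acyclic 1,3-dienes. Ring A closes as a cyclohexene by suprafacial 4π+2π addition, the new sigma bonds being C2–C3 (diene CH2 terminus to enal CH2) and C4–C5 (substituted diene terminus to the formyl-bearing carbon). C5 (ring C1) is set by the catalyst, which exposes one face of the enal, together with the endo position of the boron-bound formyl group; C4 (ring C6) forms at the same time and is made achiral in step 4. The step needs "ortho" regiochemistry, endo selectivity and facial selectivity: the first should follow from the larger HOMO coefficient at the unsubstituted terminus of a 1-alkyl diene matched with the enal CH2, the second from the Lewis-acid-bound carbonyl, the third from the catalyst. The E geometry places the C6 chain outside in the s-cis diene; a minor exo adduct, which would carry the opposite configuration at C5, is removed by chromatography at this stage.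

Step 4
Reactants: 7 methyl 3-[(1R,6S)-6-formyl-2,6-dimethylcyclohex-2-en-1-yl]propanoate
Product: 9 methyl 3-[(1S)-2,6,6-trimethylcyclohex-2-en-1-yl]propanoate, via tosylhydrazone 8 (not isolated)
Conditions: TsNHNH2, EtOH, 25 °C; then catecholborane, CHCl3, 0 °C; then NaOAc·3H2O, 60 °C
Reagents that add atoms: none
Why: Tosylhydrazone reduction (hydroboration of C=N, then loss of sulfinate and N2, a mild Wolff–Kishner-type deoxygenation) should turn the formyl group into the second C4 methyl without touching ester or alkene; C5 is unchanged in space and its descriptor becomes S only because the priorities change.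

Step 5
Reactants: 9 methyl 3-[(1S)-2,6,6-trimethylcyclohex-2-en-1-yl]propanoate; 10 prop-2-en-1-yl acetate
Product: 11 prop-2-en-1-yl 3-oxo-5-[(1S)-2,6,6-trimethylcyclohex-2-en-1-yl]pentanoate
Conditions: LiN(i-Pr)2 (2.5 equiv), 10 (2.5 equiv), THF, −78 °C; then 9, −78 to −20 °C; aq. NH4Cl
Reagents that add atoms: none
Why: Crossed Claisen condensation of the lithium enolate of allyl acetate with the methyl ester is driven by deprotonation of the beta-keto ester formed; the allyl ester is chosen for neutral removal later.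

Step 6
Reactants: 11 prop-2-en-1-yl 3-oxo-5-[(1S)-2,6,6-trimethylcyclohex-2-en-1-yl]pentanoate
Product: 12 prop-2-en-1-yl (1R,4aS,8aS)-5,5,8a-trimethyl-2-oxodecahydronaphthalene-1-carboxylate
Conditions: SnCl4 (2 equiv), CH2Cl2, 0 to 25 °C
Reagents that add atoms: none
Why: Cation–olefin cyclization: the tin-bound enol protonates the ring alkene at C1 and the tertiary C10 cation is captured by enol carbon C9 through a chair transition state with the C5 side chain equatorial, so C5 should dictate the trans ring fusion at C10; the enolizable C9 settles with the ester equatorial.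

Step 7
Reactants: 13 2,5-dimethoxybenzene-1,4-dicarbaldehyde
Product: 14 2-hydroxy-5-methoxybenzene-1,4-dicarbaldehyde
Conditions: BCl3 (1.0 equiv), CH2Cl2, −78 to 0 °C; then H2O
Reagents that add atoms: none
Why: Lewis acid ether cleavage assisted by chelation to the ortho formyl group; one equivalent limits the reaction to one of the two equivalent methoxy groups, and unchanged 13 is recycled.

Step 8
Reactants: 14 2-hydroxy-5-methoxybenzene-1,4-dicarbaldehyde
Product: 15 2-hydroxy-4-(hydroxymethyl)-5-methoxybenzaldehyde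
Conditions: NaBH4 (0.3 equiv), NaOH (1.1 equiv), MeOH–H2O, −10 °C
Reagents that add atoms: none
Why: Chemoselective borohydride reduction: the phenoxide deactivates the ortho (salicyl) formyl group by conjugation, so hydride should attack only the formyl group meta to it.

Step 9
Reactants: 15 2-hydroxy-4-(hydroxymethyl)-5-methoxybenzaldehyde
Product: 16 2-[(tert-butyldimethylsilyl)oxy]-4-{[(tert-butyldimethylsilyl)oxy]methyl}-5-methoxybenzaldehyde
Conditions: TBSCl (2.5 equiv), imidazole, DMF, 25 °C
Reagents that add atoms: tert-butyldimethylsilyl chloride, CC(C)(C)[Si](C)(C)Cl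
Why: Standard silylation protects the phenol and the primary alcohol in one operation.

Step 10
Reactants: 16 2-[(tert-butyldimethylsilyl)oxy]-4-{[(tert-butyldimethylsilyl)oxy]methyl}-5-methoxybenzaldehyde
Product: 17 (2-[(tert-butyldimethylsilyl)oxy]-4-{[(tert-butyldimethylsilyl)oxy]methyl}-5-methoxyphenyl)methanol
Conditions: NaBH4, MeOH–THF, −20 °C
Reagents that add atoms: none
Why: Borohydride reduction of the aldehyde; the low temperature should suppress migration of the aryl silyl group to the new benzylic oxygen.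

Step 11
Reactants: 17 (2-[(tert-butyldimethylsilyl)oxy]-4-{[(tert-butyldimethylsilyl)oxy]methyl}-5-methoxyphenyl)methanol
Product: 18 1-(bromomethyl)-2-[(tert-butyldimethylsilyl)oxy]-4-{[(tert-butyldimethylsilyl)oxy]methyl}-5-methoxybenzene
Conditions: CBr4, PPh3, CH2Cl2, 0 °C
Reagents that add atoms: tetrabromomethane, BrC(Br)(Br)Br
Why: Appel bromination of the electron-rich benzylic alcohol under neutral conditions that both silyl ethers tolerate.

Step 12
Reactants: 12 prop-2-en-1-yl (1R,4aS,8aS)-5,5,8a-trimethyl-2-oxodecahydronaphthalene-1-carboxylate; 18 1-(bromomethyl)-2-[(tert-butyldimethylsilyl)oxy]-4-{[(tert-butyldimethylsilyl)oxy]methyl}-5-methoxybenzene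
Product: 19 prop-2-en-1-yl (1R,4aS,8aS)-1-(2-[(tert-butyldimethylsilyl)oxy]-4-{[(tert-butyldimethylsilyl)oxy]methyl}-5-methoxybenzyl)-5,5,8a-trimethyl-2-oxodecahydronaphthalene-1-carboxylate
Conditions: NaH (1.1 equiv), DMF, 0 °C; then 18, 0 to 25 °C
Reagents that add atoms: none
Why: C-Alkylation of the beta-keto ester enolate with a reactive benzylic bromide; the ester confines enolization to C9 and the electrophile should enter anti to the axial C10 methyl (this C9 configuration is provisional and is reset in step 13).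

Step 13
Reactants: 19 prop-2-en-1-yl (1R,4aS,8aS)-1-(2-[(tert-butyldimethylsilyl)oxy]-4-{[(tert-butyldimethylsilyl)oxy]methyl}-5-methoxybenzyl)-5,5,8a-trimethyl-2-oxodecahydronaphthalene-1-carboxylate
Product: 21 (1R,4aS,8aS)-1-(2-[(tert-butyldimethylsilyl)oxy]-4-{[(tert-butyldimethylsilyl)oxy]methyl}-5-methoxybenzyl)-5,5,8a-trimethyloctahydronaphthalen-2(1H)-one, via beta-keto acid 20 (not isolated)
Conditions: Pd(PPh3)4 (5 mol %), morpholine (5 equiv), THF, 40 °C
Reagents that add atoms: none
Why: Tsuji–Trost deallylation by zerovalent palladium with morpholine as allyl acceptor, then spontaneous decarboxylation; protonation and amine-mediated equilibration of C9 should place the benzyl group equatorial (C9–H alpha), the thermodynamically favoured epimer.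

Step 14
Reactants: 21 (1R,4aS,8aS)-1-(2-[(tert-butyldimethylsilyl)oxy]-4-{[(tert-butyldimethylsilyl)oxy]methyl}-5-methoxybenzyl)-5,5,8a-trimethyloctahydronaphthalen-2(1H)-one; 4 methyltriphenylphosphonium bromide
Product: 22 tert-butyl({2-[(tert-butyldimethylsilyl)oxy]-5-methoxy-4-{[(1S,4aS,8aS)-5,5,8a-trimethyl-2-methylidenedecahydronaphthalen-1-yl]methyl}benzyl}oxy)dimethylsilane
Conditions: 4, KN(SiMe3)2, THF, 0 °C; then 21, 65 °C
Reagents that add atoms: none
Why: Wittig methylenation of the hindered C8 ketone installs the exocyclic alkene; any enolization at C9 only returns the equatorial epimer.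

Step 15
Reactants: 22 tert-butyl({2-[(tert-butyldimethylsilyl)oxy]-5-methoxy-4-{[(1S,4aS,8aS)-5,5,8a-trimethyl-2-methylidenedecahydronaphthalen-1-yl]methyl}benzyl}oxy)dimethylsilane
Product: 23 5-(hydroxymethyl)-4-methoxy-2-{[(1S,4aS,8aS)-5,5,8a-trimethyl-2-methylidenedecahydronaphthalen-1-yl]methyl}phenol
Conditions: Bu4NF (2.5 equiv), THF, 0 °C; aq. NH4Cl
Reagents that add atoms: none
Why: Fluoride cleaves both silyl ethers and frees the phenol ortho to C11 and the hydroxymethyl group, which is needed as a directing group in step 19.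

Step 16
Reactants: 23 5-(hydroxymethyl)-4-methoxy-2-{[(1S,4aS,8aS)-5,5,8a-trimethyl-2-methylidenedecahydronaphthalen-1-yl]methyl}phenol
Product: 24 5-(hydroxymethyl)-4,4-dimethoxy-2-{[(1S,4aS,8aS)-5,5,8a-trimethyl-2-methylidenedecahydronaphthalen-1-yl]methyl}cyclohexa-2,5-dien-1-one
Conditions: PhI(OAc)2, MeOH, 0 °C
Reagents that add atoms: methanol, CO
Why: Oxidative dearomatization of a para-methoxyphenol by hypervalent iodine with methanol capture para to the phenolic oxygen gives the quinone monoketal with the free carbonyl at C2' next to the alkyl-bearing carbon.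

Step 17
Reactants: 24 5-(hydroxymethyl)-4,4-dimethoxy-2-{[(1S,4aS,8aS)-5,5,8a-trimethyl-2-methylidenedecahydronaphthalen-1-yl]methyl}cyclohexa-2,5-dien-1-one
Product: 25 (1S,6R)-4-(hydroxymethyl)-5,5-dimethoxy-1-{[(1S,4aS,8aS)-5,5,8a-trimethyl-2-methylidenedecahydronaphthalen-1-yl]methyl}-7-oxabicyclo[4.1.0]hept-3-en-2-one
Conditions: Ph3COOH, NaN(SiMe3)2 (3 equiv), D-(−)-diisopropyl tartrate, PhMe, −40 °C
Reagents that add atoms: triphenylmethyl hydroperoxide, OOC(c1ccccc1)(c1ccccc1)c1ccccc1
Why: Weitz–Scheffer (nucleophilic) epoxidation: the peroxide should attack the unsubstituted beta-carbon C6' and not the substituted beta-carbon C4', so only the alkyl-bearing double bond reacts; the sodium tartrate-bound peroxide selects the face and sets both epoxide centres by reagent control.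

Step 18
Reactants: 25 (1S,6R)-4-(hydroxymethyl)-5,5-dimethoxy-1-{[(1S,4aS,8aS)-5,5,8a-trimethyl-2-methylidenedecahydronaphthalen-1-yl]methyl}-7-oxabicyclo[4.1.0]hept-3-en-2-one
Product: 26 (1S,6R)-4-(hydroxymethyl)-1-{[(1S,4aS,8aS)-5,5,8a-trimethyl-2-methylidenedecahydronaphthalen-1-yl]methyl}-7-oxabicyclo[4.1.0]hept-3-ene-2,5-dione
Conditions: oxalic acid, SiO2, H2O, CH2Cl2, 25 °C
Reagents that add atoms: water, O
Why: Mild acid hydrolysis of the dimethyl ketal releases the C5' carbonyl; epoxide and exocyclic alkene should survive these conditions.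

Step 19
Reactants: 26 (1S,6R)-4-(hydroxymethyl)-1-{[(1S,4aS,8aS)-5,5,8a-trimethyl-2-methylidenedecahydronaphthalen-1-yl]methyl}-7-oxabicyclo[4.1.0]hept-3-ene-2,5-dione
Product: 27 (1S,5S,6S)-5-hydroxy-4-(hydroxymethyl)-1-{[(1S,4aS,8aS)-5,5,8a-trimethyl-2-methylidenedecahydronaphthalen-1-yl]methyl}-7-oxabicyclo[4.1.0]hept-3-en-2-one
Conditions: NaBH(OAc)3, AcOH, MeCN, −20 °C
Reagents that add atoms: none
Why: Hydroxyl-directed reduction: the acetoxyborohydride bound to the C4' hydroxymethyl group should deliver hydride only to the adjacent C5' carbonyl (C2' is out of reach and flanked by the quaternary epoxide carbon), on the face anti to the epoxide, giving the cis hydroxy epoxide.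

**Compound list**
1 | methyl 4-oxobutanoate | COC(=O)CCC=O | starting material
2 | 2-(triphenylphosphoranylidene)propanal | CC(C=O)=P(c1ccccc1)(c1ccccc1)c1ccccc1 | starting material
3 | methyl (4E)-5-methyl-6-oxohex-4-enoate | COC(=O)CC/C=C(\C)C=O | intermediate
4 | methyltriphenylphosphonium bromide | C[P+](c1ccccc1)(c1ccccc1)c1ccccc1.[Br-] | starting material
5 | methyl (4E)-5-methylhepta-4,6-dienoate | COC(=O)CC/C=C(\C)C=C | intermediate
6 | methacrolein (2-methylprop-2-enal) | CC(=C)C=O | starting material
7 | methyl 3-[(1R,6S)-6-formyl-2,6-dimethylcyclohex-2-en-1-yl]propanoate (formyl cis to the propanoate chain) | COC(=O)CC[C@H]1[C@@](C)(C=O)CCC=C1C | intermediate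
8 | (E)-N-tosylhydrazone of 7 | COC(=O)CC[C@H]1[C@@](C)(/C=N/NS(=O)(=O)c2ccc(C)cc2)CCC=C1C | intermediate
9 | methyl 3-[(1S)-2,6,6-trimethylcyclohex-2-en-1-yl]propanoate | COC(=O)CC[C@H]1C(C)(C)CCC=C1C | intermediate
10 | prop-2-en-1-yl acetate | CC(=O)OCC=C | starting material
11 | prop-2-en-1-yl 3-oxo-5-[(1S)-2,6,6-trimethylcyclohex-2-en-1-yl]pentanoate | C=CCOC(=O)CC(=O)CC[C@H]1C(C)(C)CCC=C1C | intermediate
12 | prop-2-en-1-yl (1R,4aS,8aS)-5,5,8a-trimethyl-2-oxodecahydronaphthalene-1-carboxylate (trans-decalin, ester equatorial) | O=C1CC[C@H]2C(C)(C)CCC[C@]2(C)[C@H]1C(=O)OCC=C | intermediate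
13 | 2,5-dimethoxybenzene-1,4-dicarbaldehyde | COc1cc(C=O)c(OC)cc1C=O | starting material
14 | 2-hydroxy-5-methoxybenzene-1,4-dicarbaldehyde | COc1cc(C=O)c(O)cc1C=O | intermediate
15 | 2-hydroxy-4-(hydroxymethyl)-5-methoxybenzaldehyde | COc1cc(C=O)c(O)cc1CO | intermediate
16 | 2-[(tert-butyldimethylsilyl)oxy]-4-{[(tert-butyldimethylsilyl)oxy]methyl}-5-methoxybenzaldehyde | COc1cc(C=O)c(O[Si](C)(C)C(C)(C)C)cc1CO[Si](C)(C)C(C)(C)C | intermediate
17 | (2-[(tert-butyldimethylsilyl)oxy]-4-{[(tert-butyldimethylsilyl)oxy]methyl}-5-methoxyphenyl)methanol | COc1cc(CO)c(O[Si](C)(C)C(C)(C)C)cc1CO[Si](C)(C)C(C)(C)C | intermediate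
18 | 1-(bromomethyl)-2-[(tert-butyldimethylsilyl)oxy]-4-{[(tert-butyldimethylsilyl)oxy]methyl}-5-methoxybenzene | COc1cc(CBr)c(O[Si](C)(C)C(C)(C)C)cc1CO[Si](C)(C)C(C)(C)C | intermediate
19 | prop-2-en-1-yl (1R,4aS,8aS)-1-(2-[(tert-butyldimethylsilyl)oxy]-4-{[(tert-butyldimethylsilyl)oxy]methyl}-5-methoxybenzyl)-5,5,8a-trimethyl-2-oxodecahydronaphthalene-1-carboxylate (benzyl alpha, ester beta) | O=C1CC[C@H]2C(C)(C)CCC[C@]2(C)[C@@]1(Cc1cc(OC)c(CO[Si](C)(C)C(C)(C)C)cc1O[Si](C)(C)C(C)(C)C)C(=O)OCC=C | intermediate
20 | beta-keto acid from 19 (free carboxylic acid in place of the allyl ester) | O=C1CC[C@H]2C(C)(C)CCC[C@]2(C)[C@@]1(Cc1cc(OC)c(CO[Si](C)(C)C(C)(C)C)cc1O[Si](C)(C)C(C)(C)C)C(=O)O | intermediate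
21 | (1R,4aS,8aS)-1-(2-[(tert-butyldimethylsilyl)oxy]-4-{[(tert-butyldimethylsilyl)oxy]methyl}-5-methoxybenzyl)-5,5,8a-trimethyloctahydronaphthalen-2(1H)-one (benzyl equatorial) | O=C1CC[C@H]2C(C)(C)CCC[C@]2(C)[C@H]1Cc1cc(OC)c(CO[Si](C)(C)C(C)(C)C)cc1O[Si](C)(C)C(C)(C)C | intermediate
22 | bis(tert-butyldimethylsilyl) ether of 23 | C=C1CC[C@H]2C(C)(C)CCC[C@]2(C)[C@H]1Cc1cc(OC)c(CO[Si](C)(C)C(C)(C)C)cc1O[Si](C)(C)C(C)(C)C | intermediate
23 | 5-(hydroxymethyl)-4-methoxy-2-{[(1S,4aS,8aS)-5,5,8a-trimethyl-2-methylidenedecahydronaphthalen-1-yl]methyl}phenol | C=C1CC[C@H]2C(C)(C)CCC[C@]2(C)[C@H]1Cc1cc(OC)c(CO)cc1O | intermediate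
24 | 5-(hydroxymethyl)-4,4-dimethoxy-2-{[(1S,4aS,8aS)-5,5,8a-trimethyl-2-methylidenedecahydronaphthalen-1-yl]methyl}cyclohexa-2,5-dien-1-one | C=C1CC[C@H]2C(C)(C)CCC[C@]2(C)[C@H]1CC1=CC(OC)(OC)C(CO)=CC1=O | intermediate
25 | (1S,6R)-4-(hydroxymethyl)-5,5-dimethoxy-1-{[(1S,4aS,8aS)-5,5,8a-trimethyl-2-methylidenedecahydronaphthalen-1-yl]methyl}-7-oxabicyclo[4.1.0]hept-3-en-2-one | C=C1CC[C@H]2C(C)(C)CCC[C@]2(C)[C@H]1C[C@]12O[C@H]1C(OC)(OC)C(CO)=CC2=O | intermediate
26 | (1S,6R)-4-(hydroxymethyl)-1-{[(1S,4aS,8aS)-5,5,8a-trimethyl-2-methylidenedecahydronaphthalen-1-yl]methyl}-7-oxabicyclo[4.1.0]hept-3-ene-2,5-dione | C=C1CC[C@H]2C(C)(C)CCC[C@]2(C)[C@H]1C[C@]12O[C@H]1C(=O)C(CO)=CC2=O | intermediate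
27 | (1S,5S,6S)-5-hydroxy-4-(hydroxymethyl)-1-{[(1S,4aS,8aS)-5,5,8a-trimethyl-2-methylidenedecahydronaphthalen-1-yl]methyl}-7-oxabicyclo[4.1.0]hept-3-en-2-one (hydroxyl cis to the epoxide) | C=C1CC[C@H]2C(C)(C)CCC[C@]2(C)[C@H]1C[C@]12O[C@H]1[C@@H](O)C(CO)=CC2=O | target

**Step count and risks**

Total step count: 19. Longest linear sequence: 14 steps (steps 1–6 and 12–19); the arene branch (steps 7–11) joins at step 12.

Steps most likely to fail:

Step 3. What may go wrong is erosion of regio-, endo- or facial selectivity: the C10 methyl of the diene directs against the C5 substituent, and an exo pathway delivers the mirror-image configuration at C5. Turnover may also be slow if the ester competes for the boron catalyst. The fallback runs from 5 to 9 and replaces catalyst control by resolution. 5 and 6 are combined with EtAlCl2 in CH2Cl2 at −78 °C, which should give racemic methyl 3-[(1R*,6S*)-6-formyl-2,6-dimethylcyclohex-2-en-1-yl]propanoate F1. The hydrazone reduction of step 4 then gives racemic methyl 3-(2,6,6-trimethylcyclohex-2-en-1-yl)propanoate F2. LiOH in THF–H2O gives racemic 3-(2,6,6-trimethylcyclohex-2-en-1-yl)propanoic acid F3. Fractional crystallization of its salt with one enantiomer of 1-phenylethylamine, then acidification, gives 3-[(1S)-2,6,6-trimethylcyclohex-2-en-1-yl]propanoic acid F4. MeI and K2CO3 in DMF return 9.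

Step 12. What may go wrong is O-alkylation, or no reaction, at the neopentyl-like C9 between the carbonyl groups and the quaternary C10. The fallback runs from 12 and 18 to 19 and replaces the substitution by conjugate addition to an ortho-quinone methide. CsF in MeCN removes the aryl silyl group of 18 and bromide leaves, giving 3-{[(tert-butyldimethylsilyl)oxy]methyl}-4-methoxy-6-methylidenecyclohexa-2,4-dien-1-one F5 in the flask. The enol of 12 adds through C9 to its exocyclic carbon (Michael addition driven by rearomatization) to give prop-2-en-1-yl (1R,4aS,8aS)-1-(4-{[(tert-butyldimethylsilyl)oxy]methyl}-2-hydroxy-5-methoxybenzyl)-5,5,8a-trimethyl-2-oxodecahydronaphthalene-1-carboxylate F6. TBSCl and imidazole in DMF return 19.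

Step 17. What may go wrong is poor or reversed facial selectivity of peroxide addition, since the drimane stereocentres are remote and the tartrate alone must choose the face. The fallback runs from 24 to 26 and replaces reagent control by a covalently bound chiral ketal. Acetal exchange of 24 with (2S,4S)-pentane-2,4-diol and pyridinium p-toluenesulfonate in benzene gives the (2S,4S)-pentane-2,4-diyl spiroketal of 24 F7, whose axial methyl group shields one face of the C1'=C6' double bond. t-BuOOH and DBU in CH2Cl2 give the (1S,6R)-epoxide of this spiroketal F8. Oxalic acid on wet silica releases the diol and gives 26. The diol enantiomer is chosen to match the required face.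

Further compounds
F1 | step 3 | racemic methyl 3-[(1R*,6S*)-6-formyl-2,6-dimethylcyclohex-2-en-1-yl]propanoate (one enantiomer drawn) | COC(=O)CC[C@H]1[C@@](C)(C=O)CCC=C1C
F2 | step 3 | racemic methyl 3-(2,6,6-trimethylcyclohex-2-en-1-yl)propanoate | COC(=O)CCC1C(C)(C)CCC=C1C
F3 | step 3 | racemic 3-(2,6,6-trimethylcyclohex-2-en-1-yl)propanoic acid | OC(=O)CCC1C(C)(C)CCC=C1C
F4 | step 3 | 3-[(1S)-2,6,6-trimethylcyclohex-2-en-1-yl]propanoic acid | OC(=O)CC[C@H]1C(C)(C)CCC=C1C
F5 | step 12 | 3-{[(tert-butyldimethylsilyl)oxy]methyl}-4-methoxy-6-methylidenecyclohexa-2,4-dien-1-one | C=C1C=C(OC)C(CO[Si](C)(C)C(C)(C)C)=CC1=O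
F6 | step 12 | prop-2-en-1-yl (1R,4aS,8aS)-1-(4-{[(tert-butyldimethylsilyl)oxy]methyl}-2-hydroxy-5-methoxybenzyl)-5,5,8a-trimethyl-2-oxodecahydronaphthalene-1-carboxylate | O=C1CC[C@H]2C(C)(C)CCC[C@]2(C)[C@@]1(Cc1cc(OC)c(CO[Si](C)(C)C(C)(C)C)cc1O)C(=O)OCC=C
F7 | step 17 | (2S,4S)-pentane-2,4-diyl spiroketal of 24 | C=C1CC[C@H]2C(C)(C)CCC[C@]2(C)[C@H]1CC1=CC2(O[C@@H](C)C[C@H](C)O2)C(CO)=CC1=O
F8 | step 17 | (1S,6R)-epoxide of the (2S,4S)-pentane-2,4-diyl spiroketal of 24 | C=C1CC[C@H]2C(C)(C)CCC[C@]2(C)[C@H]1C[C@]12O[C@H]1C1(O[C@@H](C)C[C@H](C)O1)C(CO)=CC2=O
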